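Over the 2.50 d of the spring run, target and side product grew side by side, and I wanted to know how the new flask, with twice the partner, would split them.

all flasks: substrate 0.17 M
- spring: partner 0.13 M; protic impurity 0.034 M; run made earlier
- flask: partner 0.255 M; protic impurity 0.0340 M; time 8.0 d

spring run (percent of the substrate charged)

| time / d | side product / % | target / % |
|---|---|---|
| 0.208 | 0 | 4 |
| 0.333 | 2 | 4 |
| 0.500 | 4 | 6 |
| 0.833 | 11 | 10 |
| 1.67 | 31 | 24 |
| 2.50 | 46 | 29 |

(each reading ± 2 percentage points)

- share of side product in side product plus target at 6.0 h
- share of side product in side product plus target at 30 h
- share of side product in side product plus target at 8.0 d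
- which of side product and target there is more of at 8.0 d

- the analysis behind the earlier runs scatters by 2 percentage points, standard deviation

I read the spring table from the bottom up, taking side product over the sum of both products. The share was 61.3 % at 2.50 d, 56.4 % at 1.67 d and 52.4 % at 0.833 d. Higher up it was 33.3 % at 0.333 d, from a few points of product. Each share is a ratio of readings scattering by 2 percentage points, so I froze one number: the late share, side product over side product plus target pooled across the last two rows, 59.2 %. Two outlets, each proportional to the level in one tank, keep their split as the level falls, and I treated this selectivity the same way. The last step of the spring run added 15 points of side product against 5 points of target, but those are differences of scattered readings, so I kept the pooled value.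

For the new flask I therefore reckoned about 59.2 % at 30 h and 8.0 d, with more side product than target, and for 6.0 h something near the 33.3 % read in the spring run at 0.333 d. Carrying the share to another partner charge was my bet, untested by a single run.

The forecast gave 15 % (0 % to 35 %), 30 % (18 % to 46 %) and 38 % (25 % to 52 %), with target ahead, holding that “target formation needs partner while the side path does not”. There it parted from my reckoning.

The flask gave 43.1 %, 58.3 % and 60.7 %, with side product ahead.

    substrate → intermediate A (k = 0.110 h⁻¹)
    intermediate A → target (k = 0.0110 h⁻¹)
    intermediate A → intermediate B (k = 0.0170 h⁻¹)
    intermediate B → side product (k = 0.380 h⁻¹)
    partner + protic impurity → quenched reagent (k = 0.300 M⁻¹ h⁻¹)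

At 8.00 d the flask held 87 % of its partner, a loss of 0.0340 M beside 0.0340 M of quenched reagent, while target stood at 39.0 %. The late share lay 1.5 points below the flask's share at 8.0 d. In a neighbour flask, like this one but with 0.0085 M of protic impurity, 97 % of the partner remained, and the late share applied to its products gives 58.8 % of the substrate as side product, where that flask held 60.3 % at 8.00 d.

The numbers in the tables were generated by integration with made-up constants; the scatter is artificial.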